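**Plan**

1. Cuts, with the cyclohexane numbered C1 (quaternary), C2 (CH–CH3), C3, C4 (CH2), C5 (C=CMe2), C6 (CH with the side chain): first the aryl–O–CH2 ether (isofraxidin plus a neopentyl-type alcohol) and the aldehyde (masked as a dimethyl acetal); then the ring bond C1–C2, after adding a C3=C4 double bond and raising the CH2O carbon on C1 to a carboxyl group, which gives a γ,δ-unsaturated acid, the retron of an ester-enolate Claisen shift.
2. Enabling feature: C1 and C4 are 1,4-related across the ring, so a C4–O bond that the target does not contain can tie C4 to the carboxyl carbon on C1 as a δ-lactone (O, C=O, C1, C6, C5, C4) carrying C3–C2–CH3 as an (E)-propenyl group on C4; the [3,3] shift of its ketene acetal closes C1–C2 and erases the lactone ring.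
3. The lactone is cut at its α-methyl group, at C1–C6 (made as the lactone C=C by intramolecular Horner–Wadsworth–Emmons reaction, then reduced), at the C5–acyl bond (vinyllithium plus Weinreb amide) and at the carbinol–propenyl bond (alkenylzinc plus 2-bromo-3-methylbut-2-enal).
4. Forward order: acyclic bromo dienol → hydroxy enone → dihydropyranone (temporary ring) → saturated α-methyl lactone → cyclohexene acid (the only carbocycle built) → alcohol, ring alkene saturated → aryl ether with purchased isofraxidin → aldehyde.
5. Stereochemistry: one carbinol centre from a catalytic asymmetric alkenylation; it steers hydride to the opposite face of the lactone (future C6), is then relayed through the boat-shaped shift to C1 and C2, and is itself destroyed.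

Key step: step 9

Remark on numbering: compounds 11–14 are numbered as pyran-2-ones (O1, C2 carbonyl, C3 α-carbon, C4 side-chain carbon, C5 isopropylidene carbon, C6 carbinol carbon, propenyl C7=C8–C9); these become the carboxyl carbon, C1, C6, C5, C4, C3, C2 and the C2 methyl group of the carbocycle.
Remark on the chemistry: the configuration at C3 of lactone 13 is erased in step 9 and need not be controlled; 13 is written as the expected 3,4-trans isomer.

**Route**

Step 1
Reactants: 1 3-methylbut-2-enal
Product: 3 2-bromo-3-methylbut-2-enal, via 2,3-dibromo-3-methylbutanal 2 (not isolated)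
Conditions: Br2, CH2Cl2, 0 °C; then Et3N, 0 °C → rt
Reagents that add atoms: bromine, BrBr
Why: Bromination–dehydrobromination: Br2 adds across the trisubstituted C=C and Et3N then removes the acidic α-hydrogen with loss of the β-bromide (E1cB), which should give the α-bromo enal; no stereocentre is formed.

Step 2
Reactants: 3 2-bromo-3-methylbut-2-enal
Product: 4 (4R,5E)-3-bromo-2-methylhepta-2,5-dien-4-ol
Conditions: propyne, Cy2BH, toluene, 0 °C; Me2Zn, −78 °C; (2R)-(+)-3-exo-morpholinoisoborneol [(+)-MIB, 5 mol %], then 3, −20 → 0 °C; aq. NH4Cl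
Reagents that add atoms: propyne, CC#C
Why: Catalytic asymmetric alkenylzinc addition to an aldehyde: syn hydroboration of propyne gives the (E)-alkenylborane, boron-to-zinc exchange gives the (E)-propenylzinc reagent, and the amino-alcohol-bound zinc complex should deliver the propenyl group to the Re face of the α-branched enal (the face predicted for the (+)-ligand by the accepted zinc-bridged six-membered transition-state model), which sets the (R)-carbinol centre with the E geometry retained.

Step 3
Reactants: 5 methyl 4,4-dimethoxybutanoate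
Product: 6 N,4,4-trimethoxy-N-methylbutanamide
Conditions: MeNHOMe·HCl, i-PrMgCl, THF, −20 → 0 °C
Reagents that add atoms: N,O-dimethylhydroxylamine hydrochloride, CNOC.Cl
Why: Weinreb amide formation: the chloromagnesium amide of N,O-dimethylhydroxylamine acylates with the methyl ester and the chelated adduct does not react further, while the acetal is inert to base.

Step 4
Reactants: 4 (4R,5E)-3-bromo-2-methylhepta-2,5-dien-4-ol; 6 N,4,4-trimethoxy-N-methylbutanamide
Product: 8 (6R,7E)-6-hydroxy-1,1-dimethoxy-5-(propan-2-ylidene)non-7-en-4-one, via dilithio alkoxide–vinyllithium 7 (not isolated)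
Conditions: MeLi (1 equiv), Et2O, −78 °C; t-BuLi (2 equiv), −78 °C; then 6, THF, −78 → −20 °C; aq. NH4Cl
Reagents that add atoms: none
Why: Weinreb ketone synthesis with an alkoxide-bearing vinyllithium: MeLi removes the hydroxyl proton, two equivalents of t-BuLi effect bromine–lithium exchange to 7, and 7 adds once to amide 6 because the chelated tetrahedral adduct survives until work-up; the carbinol centre is not involved.

Step 5
Reactants: 8 (6R,7E)-6-hydroxy-1,1-dimethoxy-5-(propan-2-ylidene)non-7-en-4-one; 9 (diethoxyphosphoryl)acetic acid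
Product: 10 (2E,4R)-9,9-dimethoxy-6-oxo-5-(propan-2-ylidene)non-2-en-4-yl (diethoxyphosphoryl)acetate
Conditions: DCC, DMAP (cat.), CH2Cl2, 0 °C → rt
Reagents that add atoms: none
Why: Steglich esterification (carbodiimide/DMAP) acylates the doubly allylic secondary alcohol under neutral conditions, so that neither ionisation nor allylic transposition of the alcohol is expected.

Step 6
Reactants: 10 (2E,4R)-9,9-dimethoxy-6-oxo-5-(propan-2-ylidene)non-2-en-4-yl (diethoxyphosphoryl)acetate
Product: 11 (6R)-4-(3,3-dimethoxypropyl)-5-(propan-2-ylidene)-6-[(1E)-prop-1-en-1-yl]-5,6-dihydro-2H-pyran-2-one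
Conditions: LiCl, i-Pr2NEt, MeCN, rt → 50 °C
Reagents that add atoms: none
Why: Intramolecular Horner–Wadsworth–Emmons olefination (Masamune–Roush variant): the lithium-chelated phosphonate carbanion adds to the ketone through a six-membered ring and loses phosphate to give the endocyclic, necessarily cis enoate, and β-elimination of the acyloxy group cannot compete because the carbon between ketone and carbinol carries no hydrogen.

Step 7
Reactants: 11 (6R)-4-(3,3-dimethoxypropyl)-5-(propan-2-ylidene)-6-[(1E)-prop-1-en-1-yl]-5,6-dihydro-2H-pyran-2-one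
Product: 12 (4R,6R)-4-(3,3-dimethoxypropyl)-5-(propan-2-ylidene)-6-[(1E)-prop-1-en-1-yl]oxan-2-one
Conditions: Cu(OAc)2·H2O (5 mol %), 1,2-bis(diphenylphosphino)benzene (5 mol %), (EtO)2MeSiH, t-BuOH, toluene, rt
Reagents that add atoms: none
Why: Copper hydride-catalysed conjugate reduction of a β,β-disubstituted unsaturated lactone: allylic 1,3-strain with the isopropylidene methyl group holds the C6 propenyl group axial, so the bulky ligated copper hydride should add to C4 from the opposite face and leave the side chain cis to the propenyl group (4R), tert-butanol protonating the copper enolate; 1,6-delivery is disfavoured because the far end of the dienyl system is fully substituted.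

Step 8
Reactants: 12 (4R,6R)-4-(3,3-dimethoxypropyl)-5-(propan-2-ylidene)-6-[(1E)-prop-1-en-1-yl]oxan-2-one
Product: 13 (3R,4R,6R)-4-(3,3-dimethoxypropyl)-3-methyl-5-(propan-2-ylidene)-6-[(1E)-prop-1-en-1-yl]oxan-2-one
Conditions: LiN(i-Pr)2, THF, −78 °C; MeI, −78 → −40 °C
Reagents that add atoms: iodomethane, CI
Why: Alkylation of the kinetic lithium enolate of the δ-lactone with iodomethane, expected anti to the C4 side chain; the new centre is erased in step 9, so its configuration does not matter.

Step 9
Reactants: 13 (3R,4R,6R)-4-(3,3-dimethoxypropyl)-3-methyl-5-(propan-2-ylidene)-6-[(1E)-prop-1-en-1-yl]oxan-2-one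
Product: 16 (1S,2S,6S)-6-(3,3-dimethoxypropyl)-1,2-dimethyl-5-(propan-2-ylidene)cyclohex-3-ene-1-carboxylic acid, via silyl ketene acetal 14 (not isolated), via trimethylsilyl ester 15 (not isolated)
Conditions: LiN(i-Pr)2, THF, −78 °C; Me3SiCl/Et3N, −78 °C → rt; 65 °C (toluene, 100 °C if needed); then H2O
Reagents that add atoms: none
Why: The base removes the remaining α-hydrogen and O-silylation gives the cyclic silyl ketene acetal 14, whose C3=C2–O1–C6–C7=C8 array undergoes a [3,3]-sigmatropic (Ireland–Claisen) shift in which C3–C8 forms as the ring O1–C6 bond breaks, so the temporary lactone is traded for the cyclohexene and the carboxyl group stays on the new quaternary carbon as silyl ester 15, hydrolysed on work-up. The closest known reaction type is the ring-contracting ester-enolate Claisen rearrangement of 6-alkenyl δ-lactones to cycloalkenecarboxylic acids. The six-membered carbocycle closes through a boat-shaped transition state, the only geometry that the two-carbon tether C4–C5 between the reacting termini allows; formally it is a 6-endo SN2′ attack of the enolate carbon on its own allylic ester, made concerted and suprafacial. The quaternary centre is fixed by the ring-locked ketene acetal geometry together with bond formation on the lactone face that carries the propenyl group, which places the C1 methyl group cis to the side chain because side chain and propenyl group are cis in 13; the CH–CH3 centre is fixed by the E geometry of the propenyl group in the boat, which places its methyl group cis to the carboxyl group; both are relayed from the C6 carbinol centre, which is destroyed. The step needs the [3,3] path to beat ionisation of the doubly allylic C–O bond and needs the right allyl terminus: neutral thermal conditions in a weakly polar solvent should secure the first, and only C8 can be reached, since bonding to the isopropylidene terminus would require a four-membered ring.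

Step 10
Reactants: 16 (1S,2S,6S)-6-(3,3-dimethoxypropyl)-1,2-dimethyl-5-(propan-2-ylidene)cyclohex-3-ene-1-carboxylic acid
Product: 17 [(1S,2S,6S)-6-(3,3-dimethoxypropyl)-1,2-dimethyl-5-(propan-2-ylidene)cyclohex-3-en-1-yl]methanol
Conditions: LiAlH4, THF, 0 °C → reflux; H2O/15% NaOH work-up
Reagents that add atoms: none
Why: LiAlH4 reduction of the carboxylic acid (via its carboxylate) to the primary alcohol; the alkenes and the acetal are inert to hydride.

Step 11
Reactants: 17 [(1S,2S,6S)-6-(3,3-dimethoxypropyl)-1,2-dimethyl-5-(propan-2-ylidene)cyclohex-3-en-1-yl]methanol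
Product: 18 [(1S,2S,6S)-2-(3,3-dimethoxypropyl)-1,6-dimethyl-3-(propan-2-ylidene)cyclohexyl]methanol
Conditions: 2-nitrobenzenesulfonylhydrazide (excess), Et3N, CH2Cl2, rt
Reagents that add atoms: none
Why: Diimide reduction: diazene released from the sulfonyl hydrazide transfers two hydrogens in a concerted syn fashion to the cis-disubstituted ring alkene and does not reduce the tetrasubstituted isopropylidene alkene (selectivity by degree of substitution); no stereocentre is formed, and the step precedes attachment of the coumarin, whose C3=C4 bond would also be reduced.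

Step 12
Reactants: 18 [(1S,2S,6S)-2-(3,3-dimethoxypropyl)-1,6-dimethyl-3-(propan-2-ylidene)cyclohexyl]methanol; 19 isofraxidin (7-hydroxy-6,8-dimethoxy-2H-chromen-2-one)
Product: 21 7-{[(1S,2S,6S)-2-(3,3-dimethoxypropyl)-1,6-dimethyl-3-(propan-2-ylidene)cyclohexyl]methoxy}-6,8-dimethoxy-2H-chromen-2-one, via primary triflate 20 (not isolated)
Conditions: Tf2O, pyridine, CH2Cl2, −40 → 0 °C; then 19, Cs2CO3, DMF, rt → 50 °C
Reagents that add atoms: none
Why: Williamson-type SN2 O-alkylation: the alcohol is turned into the triflate, which cannot eliminate because its β-carbon is quaternary, and the cesium phenoxide of 19 displaces it in DMF, the best sulfonate leaving group being used to offset the neopentyl retardation; no stereocentre is involved.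

Step 13
Reactants: 21 7-{[(1S,2S,6S)-2-(3,3-dimethoxypropyl)-1,6-dimethyl-3-(propan-2-ylidene)cyclohexyl]methoxy}-6,8-dimethoxy-2H-chromen-2-one
Product: 22 7-{[(1S,2S,6S)-1,6-dimethyl-2-(3-oxopropyl)-3-(propan-2-ylidene)cyclohexyl]methoxy}-6,8-dimethoxy-2H-chromen-2-one (CNP0213227.1)
Conditions: PPTS (cat.), acetone/H2O (10:1), 45 °C
Reagents that add atoms: water, O
Why: Acid-catalysed hydrolysis (transacetalisation with acetone/water) of the dimethyl acetal releases the aldehyde, and the weak acid and low temperature are chosen so that the aldehyde does not add to the nearby tetrasubstituted alkene (carbonyl-ene or Prins reaction) and the exocyclic double bond does not migrate.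

**Compound list**

1 | 3-methylbut-2-enal | CC(C)=CC=O | starting material
2 | 2,3-dibromo-3-methylbutanal (racemic) | CC(C)(Br)C(Br)C=O | intermediate (not isolated)
3 | 2-bromo-3-methylbut-2-enal | CC(C)=C(Br)C=O | intermediate
4 | (4R,5E)-3-bromo-2-methylhepta-2,5-dien-4-ol | C/C=C/[C@@H](O)C(Br)=C(C)C | intermediate
5 | methyl 4,4-dimethoxybutanoate | COC(=O)CCC(OC)OC | starting material
6 | N,4,4-trimethoxy-N-methylbutanamide | CON(C)C(=O)CCC(OC)OC | intermediate
7 | lithium (4R,5E)-3-lithio-2-methylhepta-2,5-dien-4-olate | C/C=C/[C@@H](O[Li])C([Li])=C(C)C | intermediate (not isolated)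
8 | (6R,7E)-6-hydroxy-1,1-dimethoxy-5-(propan-2-ylidene)non-7-en-4-one | C/C=C/[C@@H](O)C(=C(C)C)C(=O)CCC(OC)OC | intermediate
9 | (diethoxyphosphoryl)acetic acid | CCOP(=O)(CC(=O)O)OCC | starting material
10 | (2E,4R)-9,9-dimethoxy-6-oxo-5-(propan-2-ylidene)non-2-en-4-yl (diethoxyphosphoryl)acetate | C/C=C/[C@@H](OC(=O)CP(=O)(OCC)OCC)C(=C(C)C)C(=O)CCC(OC)OC | intermediate
11 | (6R)-4-(3,3-dimethoxypropyl)-5-(propan-2-ylidene)-6-[(1E)-prop-1-en-1-yl]-5,6-dihydro-2H-pyran-2-one | C/C=C/[C@H]1OC(=O)C=C(CCC(OC)OC)C1=C(C)C | intermediate
12 | (4R,6R)-4-(3,3-dimethoxypropyl)-5-(propan-2-ylidene)-6-[(1E)-prop-1-en-1-yl]oxan-2-one (side chain and propenyl cis) | C/C=C/[C@H]1OC(=O)C[C@@H](CCC(OC)OC)C1=C(C)C | intermediate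
13 | (3R,4R,6R)-4-(3,3-dimethoxypropyl)-3-methyl-5-(propan-2-ylidene)-6-[(1E)-prop-1-en-1-yl]oxan-2-one | C/C=C/[C@H]1OC(=O)[C@H](C)[C@@H](CCC(OC)OC)C1=C(C)C | intermediate
14 | trimethylsilyl ketene acetal of 13: (2R,4S)-4-(3,3-dimethoxypropyl)-5-methyl-3-(propan-2-ylidene)-2-[(1E)-prop-1-en-1-yl]-6-[(trimethylsilyl)oxy]-3,4-dihydro-2H-pyran | C/C=C/[C@H]1OC(O[Si](C)(C)C)=C(C)[C@@H](CCC(OC)OC)C1=C(C)C | intermediate (not isolated)
15 | trimethylsilyl (1S,2S,6S)-6-(3,3-dimethoxypropyl)-1,2-dimethyl-5-(propan-2-ylidene)cyclohex-3-ene-1-carboxylate | C[Si](C)(C)OC(=O)[C@@]1(C)[C@@H](C)C=CC(=C(C)C)[C@@H]1CCC(OC)OC | intermediate (not isolated)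
16 | (1S,2S,6S)-6-(3,3-dimethoxypropyl)-1,2-dimethyl-5-(propan-2-ylidene)cyclohex-3-ene-1-carboxylic acid | OC(=O)[C@@]1(C)[C@@H](C)C=CC(=C(C)C)[C@@H]1CCC(OC)OC | intermediate
17 | [(1S,2S,6S)-6-(3,3-dimethoxypropyl)-1,2-dimethyl-5-(propan-2-ylidene)cyclohex-3-en-1-yl]methanol | OC[C@@]1(C)[C@@H](C)C=CC(=C(C)C)[C@@H]1CCC(OC)OC | intermediate
18 | [(1S,2S,6S)-2-(3,3-dimethoxypropyl)-1,6-dimethyl-3-(propan-2-ylidene)cyclohexyl]methanol | OC[C@@]1(C)[C@@H](C)CCC(=C(C)C)[C@@H]1CCC(OC)OC | intermediate
19 | isofraxidin (7-hydroxy-6,8-dimethoxy-2H-chromen-2-one) | COc1cc2ccc(=O)oc2c(OC)c1O | starting material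
20 | [(1S,2S,6S)-2-(3,3-dimethoxypropyl)-1,6-dimethyl-3-(propan-2-ylidene)cyclohexyl]methyl trifluoromethanesulfonate | O=S(=O)(OC[C@@]1(C)[C@@H](C)CCC(=C(C)C)[C@@H]1CCC(OC)OC)C(F)(F)F | intermediate (not isolated)
21 | 7-{[(1S,2S,6S)-2-(3,3-dimethoxypropyl)-1,6-dimethyl-3-(propan-2-ylidene)cyclohexyl]methoxy}-6,8-dimethoxy-2H-chromen-2-one | COc1cc2ccc(=O)oc2c(OC)c1OC[C@@]1(C)[C@@H](C)CCC(=C(C)C)[C@@H]1CCC(OC)OC | intermediate
22 | 7-{[(1S,2S,6S)-1,6-dimethyl-2-(3-oxopropyl)-3-(propan-2-ylidene)cyclohexyl]methoxy}-6,8-dimethoxy-2H-chromen-2-one | COc1cc2ccc(=O)oc2c(OC)c1OC[C@@]1(C)[C@@H](C)CCC(=C(C)C)[C@@H]1CCC=O | target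

**Count and risks**

Total step count: 13 (12 in the main line and 1 for amide 6). Longest linear sequence: 12 steps (1 → 22 through steps 1, 2 and 4–13).

Steps most likely to fail:

1. Step 9. What may go wrong: incomplete deprotonation of the hindered tertiary α-carbon of 13, or C- instead of O-silylation, so that little ketene acetal forms; and ionisation of the doubly allylic C–O bond at the temperature the crowded boat requires. Fallback, setting out from 12 and returning at 16: the lithium enolate of 12 is aminomethylated with dimethyl(methylidene)ammonium iodide to the 3-[(dimethylamino)methyl] lactone F1; N-methylation with MeI gives the trimethylammonium iodide F2, and NaHCO3 eliminates trimethylamine to give the α-methylene lactone F3. RhCl(PPh3)3-catalysed 1,4-hydrosilylation of this methacrylate-type ester with Et3SiH should place hydrogen on the exocyclic CH2 (the future C1 methyl group) and give the fully substituted triethylsilyl ketene acetal F4 under neutral conditions and without any deprotonation. F4 should then rearrange as in step 9 (reductive Ireland–Claisen rearrangement) to the triethylsilyl ester F5, and aqueous work-up gives 16.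

2. Step 7. What may go wrong: hydride delivery to the face syn to the propenyl group (giving the 4,6-trans lactone, which would lead to the wrong configuration at C6 of the carbocycle), or 1,6-delivery across the dienyl lactone. Fallback, setting out from 11 and returning at 12: substrate control is replaced by catalyst control, that is an asymmetric conjugate reduction with a chiral copper hydride (CuCl, NaOt-Bu, p-tol-BINAP, polymethylhydrosiloxane, toluene), a reaction type established for β-substituted unsaturated δ-lactones. Both ligand antipodes are available and the one whose facial preference reinforces anti delivery is used. No compound outside the list is made (F0).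

3. Step 12. What may go wrong: slow SN2 displacement at the neopentyl-type carbon by the doubly ortho-substituted phenoxide, so that the triflate is lost to solvent attack or skeletal rearrangement before the ether forms. Fallback, setting out from 18 and 19 and returning at 21: Mitsunobu-type redox condensation of 18 with 19 using (cyanomethylene)tributylphosphorane in toluene at 100 °C. This activates the alcohol in situ as an alkoxyphosphonium ion next to the acidic phenol and avoids a discrete sulfonate. No compound outside the list is made (F0).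

**Further compounds**

F1 | step 9 | (4R,6R)-3-[(dimethylamino)methyl]-4-(3,3-dimethoxypropyl)-5-(propan-2-ylidene)-6-[(1E)-prop-1-en-1-yl]oxan-2-one (either C3 epimer) | C/C=C/[C@H]1OC(=O)C(CN(C)C)[C@@H](CCC(OC)OC)C1=C(C)C
F2 | step 9 | {(4R,6R)-4-(3,3-dimethoxypropyl)-2-oxo-5-(propan-2-ylidene)-6-[(1E)-prop-1-en-1-yl]oxan-3-yl}-N,N,N-trimethylmethanaminium iodide | C/C=C/[C@H]1OC(=O)C(C[N+](C)(C)C)[C@@H](CCC(OC)OC)C1=C(C)C.[I-]
F3 | step 9 | (4S,6R)-4-(3,3-dimethoxypropyl)-3-methylidene-5-(propan-2-ylidene)-6-[(1E)-prop-1-en-1-yl]oxan-2-one | C/C=C/[C@H]1OC(=O)C(=C)[C@@H](CCC(OC)OC)C1=C(C)C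
F4 | step 9 | (2R,4S)-4-(3,3-dimethoxypropyl)-5-methyl-3-(propan-2-ylidene)-2-[(1E)-prop-1-en-1-yl]-6-[(triethylsilyl)oxy]-3,4-dihydro-2H-pyran | C/C=C/[C@H]1OC(O[Si](CC)(CC)CC)=C(C)[C@@H](CCC(OC)OC)C1=C(C)C
F5 | step 9 | triethylsilyl (1S,2S,6S)-6-(3,3-dimethoxypropyl)-1,2-dimethyl-5-(propan-2-ylidene)cyclohex-3-ene-1-carboxylate | CC[Si](CC)(CC)OC(=O)[C@@]1(C)[C@@H](C)C=CC(=C(C)C)[C@@H]1CCC(OC)OC
F0 | step 7 | none | none
F0 | step 12 | none | none
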